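Readings and results come from a simulation from invented constants; scatter was added.

Time is the difference here: east and north-east are one charge, read at 20 h and 30 h, so we ask how fast the excess of left-handed product sinks while the flask stands.

common to all: left-handed substrate 0.50 M; right-handed substrate 0.50 M

| charge | partner | free catalyst | added ligand | remark | time |
|---|---|---|---|---|---|
| Monday's | 0.60 M | 0.40 mM | 1.3 mM | run made earlier |  |
| Sunday's | 0.60 M | 0.90 mM | 1.3 mM | run made earlier |  |
| Tuesday's | 0.60 M | 0.60 mM | 0.65 mM | run made earlier |  |
| east | 0.600 M | 0.60 mM | 1.3 mM |  | 20 h |
| north-east | 0.600 M | 0.60 mM | 1.3 mM |  | 30 h |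

| run | time / h | left-handed product / % | right-handed product / % | left-handed substrate / % |
|---|---|---|---|---|
| Monday's | 4.00 | 3.0 | 0.2 | 47.6 |
| Monday's | 8.00 | 4.8 | 0.8 | 45.2 |
| Monday's | 12.0 | 6.2 | 0 | 42.7 |
| Monday's | 15.0 | 7.2 | 0.4 | 42.0 |
| Sunday's | 2.00 | 2.8 | 0.7 | 47.3 |
| Sunday's | 6.00 | 6.6 | 0 | 42.7 |
| Sunday's | 10.0 | 10.7 | 0.6 | 38.3 |
| Sunday's | 15.0 | 14.1 | 1.4 | 35.0 |
| Tuesday's | 2.00 | 1.9 | 0 | 47.9 |
| Tuesday's | 6.00 | 4.4 | 0.5 | 44.0 |
| Tuesday's | 10.0 | 8.8 | 0.4 | 41.3 |
| Tuesday's | 15.0 | 11.3 | 1.0 | 38.7 |

(standard deviation of a reading: 0.5 percentage points)

- free catalyst is single-handed; left-handed substrate and right-handed substrate are mirror images of each other, charged as a racemate, each of them at the stated concentration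
- candidate steps: free catalyst + right-handed substrate <-> catalyst intermediate B; 2 free catalyst -> spent catalyst; partner + catalyst intermediate B -> free catalyst + right-handed product; partner + catalyst intermediate A -> free catalyst + left-handed product; free catalyst + added ligand <-> idle complex; left-handed product <-> right-handed product; free catalyst + left-handed substrate <-> catalyst intermediate A
- an excess is the difference of the two amounts in percent of their sum
- an excess is below zero if the other one leads

- which one finishes higher in excess of left-handed product over right-handed product in the product ("neither" within 2 percentage points) (east / north-east / neither)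
- excess of left-handed product over right-handed product in the product at the end, east
- excess of left-handed product over right-handed product in the product at the end, north-east

Take the rates first. Sunday's run made 2.8% of left-handed product in its first 2.00 h but 3.4 percentage points in its last 5.00 h, so its rate, as read, fell to 0.486 of its first value. Left-handed substrate in Sunday's run had fallen to 0.700 of its charge, which leaves a factor of 0.694 that we suspect is catalyst loss.

The excess has a rate too. Pooling the readings before each run's last gives 87.8% at a product-weighted time of 8.03 h, and the last readings pool to 84.2% at 15.0 h. Extended back, that line starts at 91.9%. Its slope gives 0.0113 h⁻¹, our fading constant λ, the first-order rate at which c(left-handed product) minus c(right-handed product) dies away by racemisation. With a scatter of 0.5 points on readings of that size, it is a weak reading.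

Integrating a steady formation rate, each portion fading at λ, gives the start excess times (one minus e^(−λt)) over λt. That is 82.3% for east and 78.0% for north-east, so we say east. Since the rate sinks, product in the flask is older than the steady rate supposes, and we hold both figures as high.

The forecast differs, reading the runs “with at most slight product racemisation”: it gave 86% for east and 84.5% for north-east, and its answer to which finishes higher was neither.

The higher excess goes to east, with 80.0% there against 72.3% for north-east.

    free catalyst + right-handed substrate ⇌ catalyst intermediate B (K = 4.60 L mol⁻¹, k = 640 L mol⁻¹ h⁻¹)
    2 free catalyst → spent catalyst (k = 1100 L mol⁻¹ h⁻¹)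
    partner + catalyst intermediate B → free catalyst + right-handed product (k = 2.70 L mol⁻¹ h⁻¹)
    partner + catalyst intermediate A → free catalyst + left-handed product (k = 51.0 L mol⁻¹ h⁻¹)
    free catalyst + added ligand ⇌ idle complex, settled at all times (K = 2300 L mol⁻¹)
    left-handed product ⇌ right-handed product (k = 0.00830 h⁻¹)
    free catalyst + left-handed substrate ⇌ catalyst intermediate A (K = 13.0 L mol⁻¹, k = 13000 L mol⁻¹ h⁻¹)

Without the step from left-handed to right-handed product, north-east minus east is −0.26 points, against −7.7 points with it. East has not come to rest: at 200 h it still holds 12.9% of left-handed substrate and an excess of 10.9%, where λ with the steady rate gives 36.4%.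

On the neighbour, the east charge read at 30 h, λ gives 77.9%; the computed excess is 72.3%.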